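The numbers in the tables come from a simulation with constants of no real substance; the scatter is artificial.

A reading at 4.0 h in the flask comes 12.0 times as late as the first reading of the earlier runs, 19.98 min. By that first reading those runs already stand level: south-east product moves 0.3 percentage points from first to last reading, against a scatter of 0.5 points. The question is therefore the height of the level, not a rate.

| setting | south-east | south-west | north-east | flask |
|---|---|---|---|---|
| substrate | 0.10 M | 0.10 M | 0.10 M | 0.10 M |
| partner | 0.090 M (fed, over 15 s) | 0.090 M (fed, over 15 s) | 0.045 M (fed, over 15 s) | 0.0900 M (fed, over 15 s) |
| protic impurity | 0.020 M | 0.045 M | 0.030 M | 0.0300 M |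
| remark | run made earlier; the fed solution adds 0.25 times the starting volume | run made earlier; the fed solution adds 0.25 times the starting volume | run made earlier; the fed solution adds 0.25 times the starting volume | the fed solution adds 0.25 times the starting volume |
| time |  |  |  | 4.0 h |

- south-east (time / h: substrate / %, product / %): 0.333: 17.0, 83.0; 0.500: 16.4, 83.5; 0.667: 17.2, 83.4; 1.00: 16.1, 82.9; 1.50: 17.3, 83.5; 2.50: 16.8, 82.3; 4.00: 17.4, 83.3
- south-west (time / h: substrate / %, product / %): 0.333: 24.4, 75.0; 0.500: 25.0, 75.8; 0.667: 24.4, 76.2; 1.00: 24.6, 75.3; 1.50: 25.3, 75.7; 2.50: 24.5, 75.1; 4.00: 24.3, 75.9
- north-east (time / h: substrate / %, product / %): 0.333: 63.1, 37.0; 0.667: 62.9, 37.1; 1.00: 62.7, 37.0; 2.00: 62.6, 37.0; 4.00: 61.9, 36.7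

(readings scatter by 0.5 percentage points)

- why nothing more happens at 4.0 h, or that something still does (the partner has run out first / all of the substrate has reacted / it is still moving)
- part of the substrate gone at 4.0 h
- the product standing at 4.0 h, as a percentage of the substrate charged

- amounts are per litre of the starting volume; all of the dose is in the solution fed
- candidate steps: substrate + partner -> product; partner + protic impurity -> quenched reagent; substrate + partner + product -> 2 product
- the reaction counts as stopped when no species that holds the substrate changes by six tenths of a point or more over the second half of the time

Partner is the limiting reagent in the flask, its charge being less than that of substrate, and each candidate route to product costs one partner net. Define the quench share s as the partner charge missing from the product level, divided by the charge of protic impurity. Mean product levels of 83.1% south-east and 75.6% south-west give s = 0.344 and 0.321. The north-east run, with half that partner charge and a level of 37.0%, gives a smaller 0.268. The flask has the partner charge of the first two runs, so it takes their mean, 0.332.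

This reckoning draws the flask's product curve as follows. It starts from zero and stays under the line of partner fed so far. Its level is 80.0%, which the feed has supplied after 13.3 s. The knee therefore lies between that moment and 19.98 min, and the line then runs flat. Product crosses the falling substrate curve where the two are equal, at 0.0500 M of product, an amount the feed has supplied after 8.33 s, so the crossing lies between that earlier moment and the same first reading.

The forecast gives the partner has run out first, with 79.8% gone and 79.8% product, reasoning that “each stops because the partner runs out”. Its figure differs slightly from the 80.0% reckoned here.

    substrate + partner → product (k = 0.0270 L mol⁻¹ s⁻¹)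
    partner + protic impurity → quenched reagent (k = 0.350 L mol⁻¹ s⁻¹)
    substrate + partner + product → 2 product (k = 69.0 L² mol⁻² s⁻¹)

The flask ends with 79.8% product and 79.8% of substrate gone: the partner has run out first, with partner at 0% of its charge after 4.00 h. Protic impurity stands at 66% of its charge in the flask, so its consumed share is 34 points, beside s = 0.332. For the neighbour flask charged with 0.036 M of partner, the north-east share 0.268 reckons 28.0% product, and that neighbour stands at 28.7%.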